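The route rests on disconnecting the 2,2-dimethylchroman (benzene ring A fused to a pyran ring) at O1–C2 and C4–C4a. The phenol oxygen and its ortho carbon are bridged by a three-carbon chain whose gem-dimethyl carbon sits on oxygen. An aryl 1,1-dimethylpropargyl ether of 4'-hydroxyacetophenone carries these five carbons on O1. On heating, one pericyclic cascade forges C4–C4a, returns C2 to O1 and closes the pyran as a 2H-chromene; the para acetyl group makes both ortho carbons equivalent. The acetyl group then supplies the carbinol carbon: it is homologated, reduced enantioselectively and joined as a Weinreb amide to a resorcinol-derived epoxy aryllithium. A final deallylation closes the dihydrofuran.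

Key step: step 2

Remark: CIP analysis of the target gives S at the benzylic carbinol carbon and S at C2 of the dihydrobenzofuran; the chiral catalysts are chosen for this isomer.

Step 1
Reactants: 1 4'-hydroxyacetophenone; 2 3-chloro-3-methylbut-1-yne
Product: 3 1-[4-(2-methylbut-3-yn-2-yloxy)phenyl]ethanone
Conditions: K2CO3, KI (20 mol %), CuI (10 mol %), acetone, reflux
Reagents that add atoms: none
Why: Copper-assisted Williamson-type O-propargylation, in which the tertiary propargylic chloride is activated by monovalent copper and captured on oxygen by the para-acetylphenoxide, is the standard entry to aryl 1,1-dimethylpropargyl ethers.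

Step 2
Reactants: 3 1-[4-(2-methylbut-3-yn-2-yloxy)phenyl]ethanone
Product: 7 1-(2,2-dimethyl-2H-chromen-6-yl)ethanone, via allenyl cyclohexadienone 4 (not isolated), via allenylphenol 5 (not isolated), via ortho-quinone methide 6 (not isolated)
Conditions: 1,2-dichlorobenzene, 180 °C, Ar
Reagents that add atoms: none
Why: On heating, an aromatic propargyl Claisen [3,3] shift breaks O–CMe2 and joins the alkyne terminus to the ortho carbon (the C4–C4a bond) to give dienone 4, which enolises to allenylphenol 5; a [1,5] hydrogen shift from O–H to the central allene carbon then gives the Z-configured ortho-quinone methide 6, whose 1-oxatriene closes by a thermal disrotatory 6π oxa-electrocyclisation that forms O1–C2. The closest known reaction type is the thermal Claisen rearrangement of aryl 1,1-dimethylpropargyl ethers to 2,2-dimethyl-2H-chromenes. The only ring formed, the pyran, is closed by this electrocyclisation (formally a 6-endo closure of oxygen onto the dimethyl-substituted terminus), and no stereocenter arises because C2 carries two methyl groups. Regioselectivity needs no control because the para acetyl group leaves two equivalent ortho C–H positions, and rearomatisation in the last event drives the cascade. The selectivity that matters is six-membered chromene over 2-methylbenzofuran, which would come from 5-exo attack of a phenoxide on the allene; a neutral, aprotic medium free of fluoride and strong base keeps the reaction on the pericyclic path, and the gem-dimethyl group accelerates both the [3,3] shift and the ring closure.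

Step 3
Reactants: 7 1-(2,2-dimethyl-2H-chromen-6-yl)ethanone
Product: 8 1-(2,2-dimethyl-3,4-dihydro-2H-chromen-6-yl)ethanone
Conditions: H2 (1 atm), 10% Pd/C, EtOAc, rt
Reagents that add atoms: none
Why: Heterogeneous catalytic hydrogenation saturates the cis-disubstituted styrenic C3=C4 bond at atmospheric pressure far faster than it touches the conjugated, electron-rich aryl ketone.

Step 4
Reactants: 8 1-(2,2-dimethyl-3,4-dihydro-2H-chromen-6-yl)ethanone
Product: 9 methyl 3-(2,2-dimethyl-3,4-dihydro-2H-chromen-6-yl)-3-oxopropanoate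
Conditions: NaH, (MeO)2CO, THF, reflux; AcOH quench
Reagents that add atoms: dimethyl carbonate, COC(=O)OC
Why: Crossed Claisen condensation (C-methoxycarbonylation) of the methyl ketone enolate with non-enolisable dimethyl carbonate is pulled to completion by irreversible deprotonation of the β-keto ester by NaH.

Step 5
Reactants: 9 methyl 3-(2,2-dimethyl-3,4-dihydro-2H-chromen-6-yl)-3-oxopropanoate
Product: 10 methyl (3S)-3-(2,2-dimethyl-3,4-dihydro-2H-chromen-6-yl)-3-hydroxypropanoate
Conditions: RuCl(p-cymene)[(S,S)-TsDPEN] (1 mol %), HCO2H–Et3N (5:2), DMF, 40 °C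
Reagents that add atoms: none
Why: Noyori asymmetric transfer hydrogenation reduces only the aryl ketone through the outer-sphere Ru–H/N–H six-membered transition state, in which a CH–π contact between the cymene ligand and the aryl group fixes the orientation, so the (S,S)-catalyst delivers hydride to the face that gives the (S)-benzylic alcohol, as it does for simple aryl ketones.

Step 6
Reactants: 10 methyl (3S)-3-(2,2-dimethyl-3,4-dihydro-2H-chromen-6-yl)-3-hydroxypropanoate
Product: 11 (3S)-3-(2,2-dimethyl-3,4-dihydro-2H-chromen-6-yl)-3-hydroxy-N-methoxy-N-methylpropanamide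
Conditions: MeNH(OMe)·HCl, i-PrMgCl, THF, −20 → 0 °C; aq. NH4Cl
Reagents that add atoms: N,O-dimethylhydroxylamine hydrochloride, Cl.CNOC
Why: Direct Weinreb aminolysis of the ester by the chloromagnesium amide of N,O-dimethylhydroxylamine runs at or below 0 °C, where the magnesium alkoxide of the β-hydroxyl neither eliminates nor undergoes retro-aldol cleavage, so the stereocenter is kept.

Step 7
Reactants: 12 4,6-dibromoresorcinol
Product: 13 1,5-dibromo-2,4-bis(prop-2-en-1-yloxy)benzene
Conditions: allyl bromide, K2CO3, DMF, rt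
Reagents that add atoms: allyl bromide, C=CCBr
Why: Williamson etherification of both phenols with an unhindered allylic bromide is routine, and allyl is chosen because it tolerates aryllithium chemistry at −78 °C and dioxirane epoxidation and can be removed at the end under nearly neutral zerovalent-palladium catalysis.

Step 8
Reactants: 13 1,5-dibromo-2,4-bis(prop-2-en-1-yloxy)benzene; 14 prenyl bromide (1-bromo-3-methylbut-2-ene)
Product: 16 1-bromo-5-(3-methylbut-2-en-1-yl)-2,4-bis(prop-2-en-1-yloxy)benzene, via aryllithium 15 (not isolated)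
Conditions: n-BuLi (1.0 equiv), THF, −78 °C; CuI (10 mol %), 14, −78 → 0 °C
Reagents that add atoms: none
Why: Bromine–lithium exchange on the symmetrical dibromide stops after one exchange because a single equivalent is used and the electron-rich aryllithium resists a second one, and copper-catalysed allylic substitution at the unhindered primary carbon of prenyl bromide (SN2 mode) installs the linear prenyl group.

Step 9
Reactants: 16 1-bromo-5-(3-methylbut-2-en-1-yl)-2,4-bis(prop-2-en-1-yloxy)benzene
Product: 17 (3R)-3-{[5-bromo-2,4-bis(prop-2-en-1-yloxy)phenyl]methyl}-2,2-dimethyloxirane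
Conditions: D-fructose-derived Shi ketone (30 mol %), Oxone (2KHSO5·KHSO4·K2SO4), K2CO3, Bu4NHSO4, MeCN–CH2(OMe)2, aq. Na2B4O7/Na2EDTA buffer, 0 °C
Reagents that add atoms: potassium peroxymonosulfate (KHSO5, the oxidant in Oxone), [K+].[O-]S(=O)(=O)OO
Why: Shi asymmetric epoxidation by the chiral dioxirane attacks the electron-rich trisubstituted prenyl alkene much faster than the monosubstituted allyl ethers, and the spiro transition state of the D-fructose-derived ketone delivers oxygen to the face that makes the secondary epoxide carbon R.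

Step 10
Reactants: 17 (3R)-3-{[5-bromo-2,4-bis(prop-2-en-1-yloxy)phenyl]methyl}-2,2-dimethyloxirane; 11 (3S)-3-(2,2-dimethyl-3,4-dihydro-2H-chromen-6-yl)-3-hydroxy-N-methoxy-N-methylpropanamide
Product: 19 (3S)-1-{5-{[(2R)-3,3-dimethyloxiran-2-yl]methyl}-2,4-bis(prop-2-en-1-yloxy)phenyl}-3-(2,2-dimethyl-3,4-dihydro-2H-chromen-6-yl)-3-hydroxypropan-1-one, via aryllithium 18 (not isolated)
Conditions: 17 (1.3 equiv), n-BuLi (1.3 equiv), THF, −78 °C; then 11 pre-treated with i-PrMgCl (1.0 equiv, THF, −40 °C), −78 → −20 °C; aq. NH4Cl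
Reagents that add atoms: none
Why: Weinreb ketone synthesis, in which bromine–lithium exchange at −78 °C outpaces any reaction at the epoxide or the allyl ethers, the hydroxyl of 11 is masked in the flask as its magnesium alkoxide, and the chelated tetrahedral adduct releases the ketone only on work-up, so neither over-addition nor any change at the two stereocenters is expected.

Step 11
Reactants: 19 (3S)-1-{5-{[(2R)-3,3-dimethyloxiran-2-yl]methyl}-2,4-bis(prop-2-en-1-yloxy)phenyl}-3-(2,2-dimethyl-3,4-dihydro-2H-chromen-6-yl)-3-hydroxypropan-1-one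
Product: 21 (3S)-3-(2,2-dimethyl-3,4-dihydro-2H-chromen-6-yl)-3-hydroxy-1-[(2S)-6-hydroxy-2-(2-hydroxypropan-2-yl)-2,3-dihydro-1-benzofuran-5-yl]propan-1-one, via bisphenol epoxide 20 (not isolated)
Conditions: Pd(PPh3)4 (5 mol %), morpholine (6 equiv), THF–MeOH, rt, then 45 °C
Reagents that add atoms: none
Why: Tsuji–Trost-type deallylation with morpholine as allyl acceptor frees both phenols under nearly neutral conditions, after which the acidic para-acyl phenoxide opens the epoxide by intramolecular 5-exo-tet SN2 attack at the secondary carbon with inversion, turning the (R)-epoxide carbon into the (S)-configured C2 of the dihydrobenzofuran, while the ortho hydroxyl, which cannot reach the epoxide, ends as the chelated phenol.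

Compound list
1 | 4'-hydroxyacetophenone | CC(=O)c1ccc(O)cc1 | starting material
2 | 3-chloro-3-methylbut-1-yne | CC(C)(Cl)C#C | starting material
3 | 1-[4-(2-methylbut-3-yn-2-yloxy)phenyl]ethanone | CC(=O)c1ccc(OC(C)(C)C#C)cc1 | intermediate
4 | 4-acetyl-6-(3-methylbuta-1,2-dien-1-yl)cyclohexa-2,4-dien-1-one (racemic, transient) | CC(=O)C1=CC(C=C=C(C)C)C(=O)C=C1 | intermediate
5 | 1-[4-hydroxy-3-(3-methylbuta-1,2-dien-1-yl)phenyl]ethanone (transient) | CC(=O)c1ccc(O)c(C=C=C(C)C)c1 | intermediate
6 | (6Z)-4-acetyl-6-(3-methylbut-2-en-1-ylidene)cyclohexa-2,4-dien-1-one (transient) | CC(=O)C1=C/C(=C/C=C(C)C)C(=O)C=C1 | intermediate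
7 | 1-(2,2-dimethyl-2H-chromen-6-yl)ethanone | CC(=O)c1ccc2OC(C)(C)C=Cc2c1 | intermediate
8 | 1-(2,2-dimethyl-3,4-dihydro-2H-chromen-6-yl)ethanone | CC(=O)c1ccc2OC(C)(C)CCc2c1 | intermediate
9 | methyl 3-(2,2-dimethyl-3,4-dihydro-2H-chromen-6-yl)-3-oxopropanoate | COC(=O)CC(=O)c1ccc2OC(C)(C)CCc2c1 | intermediate
10 | methyl (3S)-3-(2,2-dimethyl-3,4-dihydro-2H-chromen-6-yl)-3-hydroxypropanoate | CC1(C)CCc2cc([C@@H](O)CC(=O)OC)ccc2O1 | intermediate
11 | (3S)-3-(2,2-dimethyl-3,4-dihydro-2H-chromen-6-yl)-3-hydroxy-N-methoxy-N-methylpropanamide | CC1(C)CCc2cc([C@@H](O)CC(=O)N(C)OC)ccc2O1 | intermediate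
12 | 4,6-dibromoresorcinol (4,6-dibromobenzene-1,3-diol) | Oc1cc(O)c(Br)cc1Br | starting material
13 | 1,5-dibromo-2,4-bis(prop-2-en-1-yloxy)benzene | C=CCOc1cc(OCC=C)c(Br)cc1Br | intermediate
14 | prenyl bromide (1-bromo-3-methylbut-2-ene) | CC(C)=CCBr | starting material
15 | [5-bromo-2,4-bis(prop-2-en-1-yloxy)phenyl]lithium (transient) | [Li]c1cc(Br)c(OCC=C)cc1OCC=C | intermediate
16 | 1-bromo-5-(3-methylbut-2-en-1-yl)-2,4-bis(prop-2-en-1-yloxy)benzene | CC(C)=CCc1cc(Br)c(OCC=C)cc1OCC=C | intermediate
17 | (3R)-3-{[5-bromo-2,4-bis(prop-2-en-1-yloxy)phenyl]methyl}-2,2-dimethyloxirane | CC1(C)O[C@@H]1Cc2cc(Br)c(OCC=C)cc2OCC=C | intermediate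
18 | {5-{[(2R)-3,3-dimethyloxiran-2-yl]methyl}-2,4-bis(prop-2-en-1-yloxy)phenyl}lithium (transient) | CC1(C)O[C@@H]1Cc2cc([Li])c(OCC=C)cc2OCC=C | intermediate
19 | (3S)-1-{5-{[(2R)-3,3-dimethyloxiran-2-yl]methyl}-2,4-bis(prop-2-en-1-yloxy)phenyl}-3-(2,2-dimethyl-3,4-dihydro-2H-chromen-6-yl)-3-hydroxypropan-1-one | CC1(C)CCc2cc([C@@H](O)CC(=O)c3cc(C[C@H]4OC4(C)C)c(OCC=C)cc3OCC=C)ccc2O1 | intermediate
20 | (3S)-1-{5-{[(2R)-3,3-dimethyloxiran-2-yl]methyl}-2,4-dihydroxyphenyl}-3-(2,2-dimethyl-3,4-dihydro-2H-chromen-6-yl)-3-hydroxypropan-1-one (transient) | CC1(C)CCc2cc([C@@H](O)CC(=O)c3cc(C[C@H]4OC4(C)C)c(O)cc3O)ccc2O1 | intermediate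
21 | (3S)-3-(2,2-dimethyl-3,4-dihydro-2H-chromen-6-yl)-3-hydroxy-1-[(2S)-6-hydroxy-2-(2-hydroxypropan-2-yl)-2,3-dihydro-1-benzofuran-5-yl]propan-1-one | CC1(C)CCc2cc([C@@H](O)CC(=O)c3cc4c(cc3O)O[C@H](C(C)(C)O)C4)ccc2O1 | target

Total step count: 11. Longest linear sequence: 8 steps (steps 1 to 6, then 10 and 11); the second branch (steps 7 to 9) joins at step 10.

Steps most likely to fail

Step 10. The union may stall if the aryllithium is spent on proton abstraction from the α-methylene of the Weinreb amide, or on slow attack at its own allyl ethers, before it adds. The magnesium alkoxide may also aggregate and slow the addition. The fallback sets out from 11 and 17 and removes the alkoxide from the coupling. Compound 11 would be silylated (TBSCl, imidazole, DMF) to (3S)-3-[(tert-butyldimethylsilyl)oxy]-3-(2,2-dimethyl-3,4-dihydro-2H-chromen-6-yl)-N-methoxy-N-methylpropanamide F1, a plain monofunctional Weinreb amide. Addition of 18 (from 17, n-BuLi, THF, −78 °C) should give the silyl-protected epoxy ketone (3S)-3-[(tert-butyldimethylsilyl)oxy]-1-{5-{[(2R)-3,3-dimethyloxiran-2-yl]methyl}-2,4-bis(prop-2-en-1-yloxy)phenyl}-3-(2,2-dimethyl-3,4-dihydro-2H-chromen-6-yl)propan-1-one F2. Buffered fluoride (Bu4NF, AcOH, THF, 0 °C) would then remove the silyl group and rejoin the route at 19.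

Step 11. After deallylation, ring closure may be slow or partly diverted to 6-endo attack at the tertiary epoxide carbon, and long exposure of the β-hydroxy ketone to amine base invites dehydration towards the chalcone. The fallback sets out from 17 and closes the dihydrofuran on the small fragment, where stronger base is harmless.
- Deallylation (Pd(PPh3)4, morpholine, THF) would give 4-bromo-6-{[(2R)-3,3-dimethyloxiran-2-yl]methyl}benzene-1,3-diol F3, which K2CO3 in MeOH should close with inversion to (2S)-5-bromo-2-(2-hydroxypropan-2-yl)-2,3-dihydro-1-benzofuran-6-ol F4.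
- Selective phenol allylation (allyl bromide, K2CO3, acetone) would give 2-[(2S)-5-bromo-6-(prop-2-en-1-yloxy)-2,3-dihydro-1-benzofuran-2-yl]propan-2-ol F5.
- n-BuLi (2.1 equiv, THF, −78 °C; the first equivalent deprotonates the tertiary alcohol) would form lithium 2-[(2S)-5-lithio-6-(prop-2-en-1-yloxy)-2,3-dihydro-1-benzofuran-2-yl]propan-2-olate F6. Addition of the chloromagnesium alkoxide of 11 would then give (3S)-3-(2,2-dimethyl-3,4-dihydro-2H-chromen-6-yl)-3-hydroxy-1-[(2S)-2-(2-hydroxypropan-2-yl)-6-(prop-2-en-1-yloxy)-2,3-dihydro-1-benzofuran-5-yl]propan-1-one F7.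
- A single deallylation (Pd(PPh3)4, morpholine, THF, rt) would rejoin the route at 21.

Step 8. Butyllithium or the aryllithium may attack the allyl ethers (SN2′ cleavage or intramolecular carbolithiation) in competition with exchange and alkylation, and a second exchange would lower the amount of mono-prenylated material. The fallback sets out from 12 and carries the phenols as methoxymethyl ethers through the organolithium step.
- MOMCl and i-Pr2NEt in CH2Cl2 would give 1,5-dibromo-2,4-bis(methoxymethoxy)benzene F8.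
- n-BuLi (1.0 equiv, THF, −78 °C) would give [5-bromo-2,4-bis(methoxymethoxy)phenyl]lithium F9, which with CuI (10 mol %) and 14 should give 1-bromo-2,4-bis(methoxymethoxy)-5-(3-methylbut-2-en-1-yl)benzene F10.
- Dilute HCl in MeOH at rt would free 4-bromo-6-(3-methylbut-2-en-1-yl)benzene-1,3-diol F11.
- Allyl bromide and K2CO3 in DMF would rejoin the route at 16.

Further compounds
F1 | step 10 | (3S)-3-[(tert-butyldimethylsilyl)oxy]-3-(2,2-dimethyl-3,4-dihydro-2H-chromen-6-yl)-N-methoxy-N-methylpropanamide | CC1(C)CCc2cc([C@@H](O[Si](C)(C)C(C)(C)C)CC(=O)N(C)OC)ccc2O1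
F2 | step 10 | (3S)-3-[(tert-butyldimethylsilyl)oxy]-1-{5-{[(2R)-3,3-dimethyloxiran-2-yl]methyl}-2,4-bis(prop-2-en-1-yloxy)phenyl}-3-(2,2-dimethyl-3,4-dihydro-2H-chromen-6-yl)propan-1-one | CC1(C)CCc2cc([C@@H](O[Si](C)(C)C(C)(C)C)CC(=O)c3cc(C[C@H]4OC4(C)C)c(OCC=C)cc3OCC=C)ccc2O1
F3 | step 11 | 4-bromo-6-{[(2R)-3,3-dimethyloxiran-2-yl]methyl}benzene-1,3-diol | CC1(C)O[C@@H]1Cc2cc(Br)c(O)cc2O
F4 | step 11 | (2S)-5-bromo-2-(2-hydroxypropan-2-yl)-2,3-dihydro-1-benzofuran-6-ol | CC(C)(O)[C@@H]1Cc2cc(Br)c(O)cc2O1
F5 | step 11 | 2-[(2S)-5-bromo-6-(prop-2-en-1-yloxy)-2,3-dihydro-1-benzofuran-2-yl]propan-2-ol | CC(C)(O)[C@@H]1Cc2cc(Br)c(OCC=C)cc2O1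
F6 | step 11 | lithium 2-[(2S)-5-lithio-6-(prop-2-en-1-yloxy)-2,3-dihydro-1-benzofuran-2-yl]propan-2-olate | CC(C)(O[Li])[C@@H]1Cc2cc([Li])c(OCC=C)cc2O1
F7 | step 11 | (3S)-3-(2,2-dimethyl-3,4-dihydro-2H-chromen-6-yl)-3-hydroxy-1-[(2S)-2-(2-hydroxypropan-2-yl)-6-(prop-2-en-1-yloxy)-2,3-dihydro-1-benzofuran-5-yl]propan-1-one | CC1(C)CCc2cc([C@@H](O)CC(=O)c3cc4c(cc3OCC=C)O[C@H](C(C)(C)O)C4)ccc2O1
F8 | step 8 | 1,5-dibromo-2,4-bis(methoxymethoxy)benzene | COCOc1cc(OCOC)c(Br)cc1Br
F9 | step 8 | [5-bromo-2,4-bis(methoxymethoxy)phenyl]lithium | [Li]c1cc(Br)c(OCOC)cc1OCOC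
F10 | step 8 | 1-bromo-2,4-bis(methoxymethoxy)-5-(3-methylbut-2-en-1-yl)benzene | CC(C)=CCc1cc(Br)c(OCOC)cc1OCOC
F11 | step 8 | 4-bromo-6-(3-methylbut-2-en-1-yl)benzene-1,3-diol | CC(C)=CCc1cc(Br)c(O)cc1O
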